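The target is cut at the two aryl C(=O)–CH2 bonds of its butyryl groups. Each outer ring has its acyl carbon C1 ortho to a free hydroxyl (ring A: C2-OH and C6-OH; ring C: C6-OH, with C2-OMe on the other side), so each is a masked salicylaldehyde. One rhodium-catalysed, chelation-assisted twofold hydroacylation of propene should turn an unsymmetrical trimeric dialdehyde into the target without protecting groups. That dialdehyde is assembled from 2,4,6-trihydroxyacetophenone (ring B) and two isomeric formyl-methylphloroglucinol monomethyl ethers, joined one after the other through ortho-quinone methides released from Mannich bases.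

Key step: step 10

Remark on the structure: the two outer rings of the target are constitutional isomers. Numbered from the acyl carbon, ring A is 2,6-dihydroxy-4-methoxy-3-methyl with the bridge at C5 (between OMe and OH), whereas ring C is 4,6-dihydroxy-2-methoxy-3-methyl with the bridge at C5 (between two OH). A dialdehyde with two ring A units would lead to an isomer of the target, so the dialdehyde is built unsymmetrically.

Step 1
Reactants: 1 2-methylphloroglucinol
Product: 3 2,4,6-trihydroxy-3-methylbenzaldehyde, via aryl iminium chloride 2 (not isolated)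
Conditions: POCl3 (1.1 equiv), DMF, EtOAc, 0 °C to rt; then H2O, 50 °C
Reagents that add atoms: N,N-dimethylformamide CN(C)C=O (formyl carbon); water O (carbonyl oxygen)
Why: Vilsmeier–Haack formylation, in which the two unsubstituted positions of 1 are equivalent and the first formyl group deactivates the ring, so one regioisomer of the monoaldehyde should result after hydrolysis of iminium salt 2.

Step 2
Reactants: 3 2,4,6-trihydroxy-3-methylbenzaldehyde
Product: 4 2,6-dihydroxy-4-methoxy-3-methylbenzaldehyde (ring A aldehyde)
Conditions: Me2SO4 (1.0 equiv), K2CO3 (1.0 equiv), acetone, rt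
Reagents that add atoms: dimethyl sulfate COS(=O)(=O)OC
Why: Williamson O-methylation, in which the C4 hydroxyl para to the formyl group is the most acidic and the least tied up in hydrogen bonding to the carbonyl, so one equivalent of base and electrophile should methylate it in preference to the two ortho hydroxyls.

Step 3
Reactants: 4 2,6-dihydroxy-4-methoxy-3-methylbenzaldehyde
Product: 5 3-[(dimethylamino)methyl]-2,6-dihydroxy-4-methoxy-5-methylbenzaldehyde (ring A Mannich base)
Conditions: CH2=NMe2+ I− (1.05 equiv), MeCN, rt; aq. NaHCO3
Reagents that add atoms: N,N-dimethylmethyleneiminium iodide C=[N+](C)C.[I-]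
Why: Mannich aminomethylation by the preformed iminium ion at C5, the only unsubstituted ring position of 4, which is activated by the ortho methoxy and the ortho and para hydroxyls, while the hydrogen-bonded aldehyde does not react with the iminium salt.

Step 4
Reactants: 5 ring A Mannich base; 6 2,4,6-trihydroxyacetophenone (3 equiv)
Product: 8 3-[(3-acetyl-2,4,6-trihydroxyphenyl)methyl]-2,6-dihydroxy-4-methoxy-5-methylbenzaldehyde (ring A–ring B dimer), via ortho-quinone methide 7 (not isolated)
Conditions: 1,4-dioxane, 100 °C, N2 sweep
Reagents that add atoms: none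
Why: Thermal retro-Mannich loss of dimethylamine from the ortho-hydroxybenzylamine gives ortho-quinone methide 7, which C3 of 6 captures by conjugate (Friedel–Crafts-type) addition with rearomatisation of ring A, and the excess of 6 holds back a second alkylation at C5 of ring B.

Step 5
Reactants: 3 2,4,6-trihydroxy-3-methylbenzaldehyde
Product: 9 2-hydroxy-4,6-bis(methoxymethoxy)-3-methylbenzaldehyde
Conditions: MOMCl (2.2 equiv), K2CO3, acetone, rt to 40 °C
Reagents that add atoms: chloromethyl methyl ether COCCl (two equivalents are incorporated)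
Why: Williamson etherification, in which the para hydroxyl and the less hindered ortho hydroxyl at C6 react while the C2 hydroxyl, wedged between the formyl and methyl groups and chelated to the carbonyl, is expected to stay free, as is usual for bis-alkylation of 3-alkyl-2,4,6-trihydroxyaryl carbonyl compounds.

Step 6
Reactants: 9 2-hydroxy-4,6-bis(methoxymethoxy)-3-methylbenzaldehyde
Product: 10 2-methoxy-4,6-bis(methoxymethoxy)-3-methylbenzaldehyde
Conditions: MeI (3 equiv), K2CO3, DMF, 40 °C
Reagents that add atoms: iodomethane CI
Why: Williamson O-methylation of the one remaining, chelated phenol with excess electrophile in a polar aprotic solvent, to which the MOM acetals and the non-enolisable aldehyde are stable.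

Step 7
Reactants: 10 2-methoxy-4,6-bis(methoxymethoxy)-3-methylbenzaldehyde
Product: 11 4,6-dihydroxy-2-methoxy-3-methylbenzaldehyde (ring C aldehyde)
Conditions: 3 M HCl (cat.), MeOH, 50 °C
Reagents that add atoms: none
Why: Acid-catalysed acetal exchange (MOM cleavage) passes both methoxymethyl groups to methanol as dimethoxymethane, and the aryl methyl ether and the aldehyde are left untouched.

Step 8
Reactants: 11 4,6-dihydroxy-2-methoxy-3-methylbenzaldehyde
Product: 12 3-[(dimethylamino)methyl]-2,4-dihydroxy-6-methoxy-5-methylbenzaldehyde (ring C Mannich base)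
Conditions: CH2=NMe2+ I− (1.05 equiv), MeCN, rt; aq. NaHCO3
Reagents that add atoms: N,N-dimethylmethyleneiminium iodide C=[N+](C)C.[I-]
Why: Mannich aminomethylation at the only unsubstituted ring position of 11, which lies between two hydroxyls and is therefore strongly nucleophilic.

Step 9
Reactants: 12 ring C Mannich base; 8 ring A–ring B dimer
Product: 14 3-({3-acetyl-5-[(3-formyl-2,4-dihydroxy-6-methoxy-5-methylphenyl)methyl]-2,4,6-trihydroxyphenyl}methyl)-2,4-dihydroxy-6-methoxy-5-methylbenzaldehyde (unsymmetrical trimeric dialdehyde), via ortho-quinone methide 13 (not isolated)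
Conditions: 1,4-dioxane, 100 °C, N2 sweep
Reagents that add atoms: none
Why: The same retro-Mannich/ortho-quinone methide capture as in step 4, in which dimer 8 offers a single unsubstituted ring position (C5 of ring B, between two hydroxyls) and 13 offers none, so only the cross-coupled trimer should form.

Step 10
Reactants: 14 unsymmetrical trimeric dialdehyde; 15 propene (gas in excess; one molecule is taken up at each formyl group)
Product: 16 target, 1-[3-({3-acetyl-5-[(3-butanoyl-2,4-dihydroxy-6-methoxy-5-methylphenyl)methyl]-2,4,6-trihydroxyphenyl}methyl)-2,4-dihydroxy-6-methoxy-5-methylphenyl]butan-1-one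
Conditions: [RhCl(C8H12)]2 (5 mol %), 1,4-bis(diphenylphosphino)butane (10 mol %), K3PO4 (20 mol %), propene (5 bar), 1,4-dioxane, 80 °C
Reagents that add atoms: propene CC=C (the second equivalent, taken up at the other formyl group; the first is reactant 15)
Why: K3PO4 turns a hydroxyl ortho to each formyl group into a phenoxide that binds monovalent rhodium, and oxidative addition of the neighbouring aldehyde C–H bond gives a five-membered chelated acyl hydride of trivalent rhodium in which chelation holds back decarbonylation. Propene inserts into the Rh–H bond and C–C reductive elimination forms the ketone and returns monovalent rhodium; this cycle runs once at the ring A aldehyde and once at the ring C aldehyde, so two molecules of propene are consumed and both carbonyl-to-CH2 bonds form in the same operation. The closest known reaction type is the rhodium-catalysed intermolecular hydroacylation of terminal alkenes with salicylaldehydes. No ring is closed and no stereocentre is formed. The step needs linear (anti-Markovnikov) insertion at both aldehydes so that n-propyl and not isopropyl ketones result, and the bisphosphine together with the two ortho substituents flanking each acyl–rhodium unit (OH/OH on ring A, OMe/OH on ring C) should disfavour the more crowded secondary alkyl complex. The acetyl group of ring B has no aldehyde C–H bond and is inert, and the acid-free medium should leave both diarylmethane bridges in place.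

Compound list
1 | 2-methylphloroglucinol (2-methylbenzene-1,3,5-triol) | Cc1c(O)cc(O)cc1O | starting material
2 | N,N-dimethyl(2,4,6-trihydroxy-3-methylbenzylidene)iminium chloride | C[N+](C)=Cc1c(O)cc(O)c(C)c1O.[Cl-] | intermediate (not isolated)
3 | 2,4,6-trihydroxy-3-methylbenzaldehyde | O=Cc1c(O)cc(O)c(C)c1O | intermediate
4 | 2,6-dihydroxy-4-methoxy-3-methylbenzaldehyde (ring A aldehyde) | O=Cc1c(O)cc(OC)c(C)c1O | intermediate
5 | 3-[(dimethylamino)methyl]-2,6-dihydroxy-4-methoxy-5-methylbenzaldehyde | CN(C)Cc1c(OC)c(C)c(O)c(C=O)c1O | intermediate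
6 | 2,4,6-trihydroxyacetophenone | CC(=O)c1c(O)cc(O)cc1O | starting material
7 | 2-hydroxy-4-methoxy-3-methyl-5-methylidene-6-oxocyclohexa-1,3-diene-1-carbaldehyde (ring A ortho-quinone methide) | C=C1C(OC)=C(C)C(O)=C(C=O)C1=O | intermediate (not isolated)
8 | 3-[(3-acetyl-2,4,6-trihydroxyphenyl)methyl]-2,6-dihydroxy-4-methoxy-5-methylbenzaldehyde | CC(=O)c1c(O)cc(O)c(Cc2c(OC)c(C)c(O)c(C=O)c2O)c1O | intermediate
9 | 2-hydroxy-4,6-bis(methoxymethoxy)-3-methylbenzaldehyde | O=Cc1c(O)c(C)c(OCOC)cc1OCOC | intermediate
10 | 2-methoxy-4,6-bis(methoxymethoxy)-3-methylbenzaldehyde | O=Cc1c(OC)c(C)c(OCOC)cc1OCOC | intermediate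
11 | 4,6-dihydroxy-2-methoxy-3-methylbenzaldehyde (ring C aldehyde) | O=Cc1c(OC)c(C)c(O)cc1O | intermediate
12 | 3-[(dimethylamino)methyl]-2,4-dihydroxy-6-methoxy-5-methylbenzaldehyde | CN(C)Cc1c(O)c(C)c(OC)c(C=O)c1O | intermediate
13 | 2-hydroxy-6-methoxy-5-methyl-3-methylidene-4-oxocyclohexa-1,5-diene-1-carbaldehyde (ring C ortho-quinone methide) | C=C1C(=O)C(C)=C(OC)C(C=O)=C1O | intermediate (not isolated)
14 | 3-({3-acetyl-5-[(3-formyl-2,4-dihydroxy-6-methoxy-5-methylphenyl)methyl]-2,4,6-trihydroxyphenyl}methyl)-2,4-dihydroxy-6-methoxy-5-methylbenzaldehyde | O=Cc1c(O)c(C)c(OC)c(Cc2c(O)c(Cc3c(O)c(C)c(OC)c(C=O)c3O)c(O)c(C(C)=O)c2O)c1O | intermediate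
15 | propene | CC=C | starting material
16 | 1-[3-({3-acetyl-5-[(3-butanoyl-2,4-dihydroxy-6-methoxy-5-methylphenyl)methyl]-2,4,6-trihydroxyphenyl}methyl)-2,4-dihydroxy-6-methoxy-5-methylphenyl]butan-1-one | CCCC(=O)c1c(O)c(C)c(OC)c(Cc2c(O)c(Cc3c(O)c(C)c(OC)c(C(=O)CCC)c3O)c(O)c(C(C)=O)c2O)c1O | target

Total step count: 10
Longest linear sequence: 7 steps (steps 1, 5, 6, 7, 8, 9, 10)

Steps most likely to fail

Step 10. Propene may insert in the branched sense and give isobutyryl groups, the second hydroacylation may stall, or the polyphenoxide may sequester the rhodium. The fallback sets out from 1 and comes back at 16, and puts the butyryl groups in by classical C-acylation before the trimer is assembled. Friedel–Crafts acylation of 1 (butanoyl chloride, AlCl3, CH2Cl2/nitrobenzene) should give 1-(2,4,6-trihydroxy-3-methylphenyl)butan-1-one F1. Methylation as in step 2 should give 1-(2,6-dihydroxy-4-methoxy-3-methylphenyl)butan-1-one F2, and aminomethylation as in step 3 its Mannich base F3. Heating F3 with 6 as in step 4 should give, through the ring A quinone methide F4, the butyryl dimer F5. In parallel, F1 is taken as in steps 5 to 7 to the bis-MOM ether F6, then its methyl ether F7, then 1-(4,6-dihydroxy-2-methoxy-3-methylphenyl)butan-1-one F8, which is aminomethylated as in step 8 to the Mannich base F9. Heating F9 with F5 as in step 9 should give, through the ring C quinone methide F10, the target 16 directly.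

Step 9. At 100 °C the bridge already present in 8 may exchange by retro-Friedel–Crafts fragmentation and give symmetrical trimers, or the quinone methide may be released too slowly. The fallback sets out from 8 and comes back at 14, and reverses the roles so that the cheap monomer can be used in excess as the trap. Dimer 8 is aminomethylated at its one free ring B position (CH2=NMe2+ I−, MeCN, rt) to the dimer Mannich base F11. Warming F11 with an excess of 11 should release the ring B quinone methide F12, which the position of 11 between its two hydroxyls captures to give 14.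

Step 5. The C2 hydroxyl may be etherified in competition with the C6 hydroxyl, which would place the later methyl ether on the wrong oxygen. The fallback sets out from 4 and comes back at 12, bypassing 9, 10 and 11, and fixes the positions without relying on a choice between the two ortho hydroxyls. Reductive amination of 4 (Me2NH, NaBH(OAc)3, THF, rt) turns its formyl carbon into the future bridge carbon and should give 2-[(dimethylamino)methyl]-5-methoxy-4-methylbenzene-1,3-diol F13, kept as its hydrochloride. The only free ring position of F13 lies between the methoxy group and a hydroxyl, so Vilsmeier–Haack formylation (POCl3, DMF; then water) should give, through the iminium chloride F14, the Mannich base 12.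

Further compounds
F1 | step 10 | 1-(2,4,6-trihydroxy-3-methylphenyl)butan-1-one | CCCC(=O)c1c(O)cc(O)c(C)c1O
F2 | step 10 | 1-(2,6-dihydroxy-4-methoxy-3-methylphenyl)butan-1-one | CCCC(=O)c1c(O)cc(OC)c(C)c1O
F3 | step 10 | 1-{3-[(dimethylamino)methyl]-2,6-dihydroxy-4-methoxy-5-methylphenyl}butan-1-one | CCCC(=O)c1c(O)c(C)c(OC)c(CN(C)C)c1O
F4 | step 10 | 2-butanoyl-3-hydroxy-5-methoxy-4-methyl-6-methylidenecyclohexa-2,4-dien-1-one | C=C1C(OC)=C(C)C(O)=C(C(=O)CCC)C1=O
F5 | step 10 | 1-{3-[(3-acetyl-2,4,6-trihydroxyphenyl)methyl]-2,6-dihydroxy-4-methoxy-5-methylphenyl}butan-1-one | CCCC(=O)c1c(O)c(C)c(OC)c(Cc2c(O)cc(O)c(C(C)=O)c2O)c1O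
F6 | step 10 | 1-[2-hydroxy-4,6-bis(methoxymethoxy)-3-methylphenyl]butan-1-one | CCCC(=O)c1c(O)c(C)c(OCOC)cc1OCOC
F7 | step 10 | 1-[2-methoxy-4,6-bis(methoxymethoxy)-3-methylphenyl]butan-1-one | CCCC(=O)c1c(OC)c(C)c(OCOC)cc1OCOC
F8 | step 10 | 1-(4,6-dihydroxy-2-methoxy-3-methylphenyl)butan-1-one | CCCC(=O)c1c(OC)c(C)c(O)cc1O
F9 | step 10 | 1-{3-[(dimethylamino)methyl]-2,4-dihydroxy-6-methoxy-5-methylphenyl}butan-1-one | CCCC(=O)c1c(OC)c(C)c(O)c(CN(C)C)c1O
F10 | step 10 | 4-butanoyl-5-hydroxy-3-methoxy-2-methyl-6-methylidenecyclohexa-2,4-dien-1-one | C=C1C(=O)C(C)=C(OC)C(C(=O)CCC)=C1O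
F11 | step 9 | 3-({3-acetyl-5-[(dimethylamino)methyl]-2,4,6-trihydroxyphenyl}methyl)-2,6-dihydroxy-4-methoxy-5-methylbenzaldehyde | CC(=O)c1c(O)c(CN(C)C)c(O)c(Cc2c(OC)c(C)c(O)c(C=O)c2O)c1O
F12 | step 9 | 3-[(3-acetyl-2,4-dihydroxy-5-methylidene-6-oxocyclohexa-1,3-dien-1-yl)methyl]-2,6-dihydroxy-4-methoxy-5-methylbenzaldehyde | CC(=O)C1=C(O)C(=C)C(=O)C(Cc2c(OC)c(C)c(O)c(C=O)c2O)=C1O
F13 | step 5 | 2-[(dimethylamino)methyl]-5-methoxy-4-methylbenzene-1,3-diol | CN(C)Cc1c(O)cc(OC)c(C)c1O
F14 | step 5 | N,N-dimethyl{3-[(dimethylamino)methyl]-2,4-dihydroxy-6-methoxy-5-methylbenzylidene}iminium chloride | CN(C)Cc1c(O)c(C)c(OC)c(C=[N+](C)C)c1O.[Cl-]
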